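**Retrosynthetic overview**

1. Target 15 comes from its N-Boc derivative 14 by base methanolysis of the pyrrole carbamate.
2. The strategy rests on this feature: each indole carries C2–H and is bonded through its C3 to pyrrole C3 or C4. Both indoles are therefore cut at N1–C2 and at the C3–pyrrole bond, giving diiodopyrrole 7 and two molecules of ortho-ethynyl trifluoroacetanilide 12.
3. Ring order: the pyrrole is bought intact, and the two indole five-membered rings are closed last, one after the other, on the pyrrole in a single flask.
4. Compound 7 comes from 1-(triisopropylsilyl)pyrrole by β,β'-diiodination, desilylation, C2 trichloroacetylation, haloform methanolysis and N-Boc protection.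
5. Compound 12 comes from 4-bromo-2-iodoaniline by iodide-selective Sonogashira coupling, desilylation and trifluoroacetylation.

Key step: step 9

Assumption: in step 9 the iodide at pyrrole C3 (next to the ester, the more electron-poor position) is taken to react first. The opposite order would pass through the regioisomeric mono-indolyl iodide and end at the same compound 14.

**Route**

Step 1
Reactants: 1 1-(triisopropylsilyl)pyrrole
Product: 2 3,4-diiodo-1-(triisopropylsilyl)pyrrole
Conditions: NIS (2.2 equiv), acetone, −78 °C to rt, dark
Reagents that add atoms: N-iodosuccinimide, O=C1CCC(=O)N1I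
Why: The triisopropylsilyl group screens both α positions, so electrophilic aromatic iodination with NIS should occur twice at the β positions (C3 and C4).

Step 2
Reactants: 2 3,4-diiodo-1-(triisopropylsilyl)pyrrole
Product: 3 3,4-diiodo-1H-pyrrole
Conditions: Bu4NF (1.05 equiv), THF, 0 °C, 10 min; cold aqueous work-up, used at once, dark
Reagents that add atoms: none
Why: Fluoride-mediated N-desilylation, driven by the strong Si–F bond, should free the pyrrole N–H without touching the C–I bonds; 3 is expected to be light- and acid-sensitive and is carried on directly.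

Step 3
Reactants: 3 3,4-diiodo-1H-pyrrole; 4 trichloroacetyl chloride
Product: 5 2,2,2-trichloro-1-(3,4-diiodo-1H-pyrrol-2-yl)ethan-1-one
Conditions: 4 (1.5 equiv), 2,6-lutidine (1.6 equiv), CH2Cl2, 0 °C to reflux, dark
Reagents that add atoms: none
Why: Uncatalysed Friedel–Crafts-type C-acylation of a pyrrole with trichloroacetyl chloride can only go to an α position (C2 and C5 are equivalent) and stops after one acylation because the ketone deactivates the ring, while 2,6-lutidine takes up the HCl that could otherwise promote iodine migration.

Step 4
Reactants: 5 2,2,2-trichloro-1-(3,4-diiodo-1H-pyrrol-2-yl)ethan-1-one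
Product: 6 methyl 3,4-diiodo-1H-pyrrole-2-carboxylate
Conditions: NaOMe (0.3 equiv), MeOH, 0 °C to rt
Reagents that add atoms: methanol, CO
Why: Haloform-type acyl substitution, in which methoxide adds to the ketone and expels the trichloromethyl anion, should give the methyl ester under conditions that leave the C–I bonds alone.

Step 5
Reactants: 6 methyl 3,4-diiodo-1H-pyrrole-2-carboxylate
Product: 7 methyl 1-(tert-butoxycarbonyl)-3,4-diiodopyrrole-2-carboxylate
Conditions: Boc2O (1.3 equiv), DMAP (0.1 equiv), MeCN, rt
Reagents that add atoms: di-tert-butyl dicarbonate, CC(C)(C)OC(=O)OC(=O)OC(C)(C)C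
Why: DMAP-catalysed N-acylation of the acidic pyrrole N–H with Boc2O; the carbamate prevents N–H deprotonation in step 9 and makes the iodopyrrole more electron-poor for oxidative addition.

Step 6
Reactants: 8 4-bromo-2-iodoaniline; 9 trimethylsilylacetylene
Product: 10 4-bromo-2-[(trimethylsilyl)ethynyl]aniline
Conditions: 9 (1.1 equiv), PdCl2(PPh3)2 (2 mol %), CuI (4 mol %), Et3N, THF, rt
Reagents that add atoms: none
Why: Sonogashira coupling, selective for the C–I bond because zerovalent palladium inserts into aryl iodides far faster than into aryl bromides at room temperature.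

Step 7
Reactants: 10 4-bromo-2-[(trimethylsilyl)ethynyl]aniline
Product: 11 4-bromo-2-ethynylaniline
Conditions: K2CO3 (0.2 equiv), MeOH, rt
Reagents that add atoms: none
Why: Base-catalysed methanolysis of the alkynyl C–Si bond (protodesilylation) should free the terminal alkyne without affecting the aniline or the bromide.

Step 8
Reactants: 11 4-bromo-2-ethynylaniline
Product: 12 N-(4-bromo-2-ethynylphenyl)-2,2,2-trifluoroacetamide
Conditions: (CF3CO)2O (1.2 equiv), Et3N (1.5 equiv), CH2Cl2, 0 °C
Reagents that add atoms: trifluoroacetic anhydride, O=C(OC(=O)C(F)(F)F)C(F)(F)F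
Why: N-acylation of the aniline with trifluoroacetic anhydride gives the acidic trifluoroacetanilide needed as the nitrogen nucleophile of step 9; it is placed after desilylation because base or fluoride treatment of a silylated anilide could cyclise or deacylate it.

Step 9
Reactants: 7 methyl 1-(tert-butoxycarbonyl)-3,4-diiodopyrrole-2-carboxylate; 12 N-(4-bromo-2-ethynylphenyl)-2,2,2-trifluoroacetamide (2.6 equiv)
Product: 14 methyl 1-(tert-butoxycarbonyl)-3,4-bis(5-bromo-1H-indol-3-yl)pyrrole-2-carboxylate, via mono-indolyl iodide 13 (not isolated)
Conditions: Pd(PPh3)4 (10 mol %), Cs2CO3 (6 equiv), degassed MeCN, rt then 50 °C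
Reagents that add atoms: none
Why: Zerovalent palladium inserts into a pyrrolyl C–I bond of 7, the pyrrolyl palladium iodide (divalent palladium) binds the alkyne of 12, the cesium trifluoroacetamidate nitrogen attacks the activated alkyne anti to palladium to form N1–C2, and reductive elimination from the indol-3-yl pyrrolyl palladium species forms the C3–pyrrole bond; the cycle repeats at the second iodide of 13, and carbonate cleaves the labile N-trifluoroacetyl groups so that N–H indoles result. The closest known reaction type is the aminopalladation and reductive elimination annulation of ortho-alkynyl trifluoroacetanilides with aryl, heteroaryl and vinyl halides to 3-substituted indoles, which includes the 2-unsubstituted series from ortho-ethynyl trifluoroacetanilides and double annulations onto vicinal dihalides. Each of the two indole five-membered rings closes in a 5-endo-dig mode by nitrogen attack on the palladium-bound alkyne, and no stereocentre is formed. The step needs insertion at the pyrrolyl C–I bonds and not at the aryl C–Br bonds, and cyclisation ahead of alkynyl coupling of the terminal alkyne, which would lead to 2-pyrrolyl indoles. The weak C–I bonds on a pyrrole made electron-poor by the ester and the N-Boc group, the mild temperature, the absence of copper and the fully ionised acidic trifluoroacetamide should secure both, and the bromine para to nitrogen in 12 ends up at indole C5. The excess of 12 compensates for its base-mediated cyclisation to plain 5-bromoindole.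

Step 10
Reactants: 14 methyl 1-(tert-butoxycarbonyl)-3,4-bis(5-bromo-1H-indol-3-yl)pyrrole-2-carboxylate
Product: 15 methyl 3,4-bis(5-bromo-1H-indol-3-yl)-1H-pyrrole-2-carboxylate
Conditions: K2CO3 (0.5 equiv), MeOH/THF, rt, N2
Reagents that add atoms: none
Why: Base-catalysed methanolysis of the N-acyl azole type carbamate (the pyrrolide stabilised by the C2 ester is a good leaving group) should remove the Boc group at room temperature, while transesterification of the methyl ester in methanol is degenerate and the acid-sensitive 2-unsubstituted indoles never meet acid.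

**Compound list**

1 | 1-(triisopropylsilyl)pyrrole | CC(C)[Si](C(C)C)(C(C)C)n1cccc1 | starting material
2 | 3,4-diiodo-1-(triisopropylsilyl)pyrrole | CC(C)[Si](C(C)C)(C(C)C)n1cc(I)c(I)c1 | intermediate
3 | 3,4-diiodo-1H-pyrrole | Ic1c[nH]cc1I | intermediate
4 | trichloroacetyl chloride | O=C(Cl)C(Cl)(Cl)Cl | starting material
5 | 2,2,2-trichloro-1-(3,4-diiodo-1H-pyrrol-2-yl)ethan-1-one | O=C(c1[nH]cc(I)c1I)C(Cl)(Cl)Cl | intermediate
6 | methyl 3,4-diiodo-1H-pyrrole-2-carboxylate | COC(=O)c1[nH]cc(I)c1I | intermediate
7 | methyl 1-(tert-butoxycarbonyl)-3,4-diiodopyrrole-2-carboxylate | COC(=O)c1c(I)c(I)cn1C(=O)OC(C)(C)C | intermediate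
8 | 4-bromo-2-iodoaniline | Nc1ccc(Br)cc1I | starting material
9 | trimethylsilylacetylene | C#C[Si](C)(C)C | starting material
10 | 4-bromo-2-[(trimethylsilyl)ethynyl]aniline | C[Si](C)(C)C#Cc1cc(Br)ccc1N | intermediate
11 | 4-bromo-2-ethynylaniline | C#Cc1cc(Br)ccc1N | intermediate
12 | N-(4-bromo-2-ethynylphenyl)-2,2,2-trifluoroacetamide | C#Cc1cc(Br)ccc1NC(=O)C(F)(F)F | intermediate
13 | methyl 1-(tert-butoxycarbonyl)-3-(5-bromo-1H-indol-3-yl)-4-iodopyrrole-2-carboxylate (not isolated) | COC(=O)c1c(-c2c[nH]c3ccc(Br)cc23)c(I)cn1C(=O)OC(C)(C)C | intermediate
14 | methyl 1-(tert-butoxycarbonyl)-3,4-bis(5-bromo-1H-indol-3-yl)pyrrole-2-carboxylate | COC(=O)c1c(-c2c[nH]c3ccc(Br)cc23)c(-c2c[nH]c3ccc(Br)cc23)cn1C(=O)OC(C)(C)C | intermediate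
15 | methyl 3,4-bis(5-bromo-1H-indol-3-yl)-1H-pyrrole-2-carboxylate | COC(=O)c1[nH]cc(-c2c[nH]c3ccc(Br)cc23)c1-c1c[nH]c2ccc(Br)cc12 | target

**Step count**

Total step count: 10. Longest linear sequence: 7 steps (steps 1 to 5, 9 and 10). The alkyne branch (steps 6 to 8) joins at step 9.

**Steps most likely to fail**

Step 9. The second annulation may stall because the second pyrrolyl palladium species is flanked by an indolyl group. Other possible failures are alkynyl coupling of the terminal alkyne in place of cyclisation, protodepalladation that consumes 12 as 5-bromoindole, and base-induced loss or transfer of the Boc group that deactivates the remaining iodide. Boc transfer to an indole nitrogen alone would be harmless, since step 10 cleaves every azole carbamate.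

The fallback is a double Suzuki–Miyaura coupling that sets out from 7. The boron partner is tert-butyl 5-bromo-3-(4,4,5,5-tetramethyl-1,3,2-dioxaborolan-2-yl)indole-1-carboxylate F1. It would be made from commercial tert-butyl 5-bromoindole-1-carboxylate by carbamate-directed C3–H borylation with B2pin2, [Ir(OMe)(cod)]2 and 4,4'-di-tert-butyl-2,2'-bipyridine in THF at 60 °C. Coupling of 7 with F1 (2.5 equiv) under PdCl2(dppf) and K3PO4 in dioxane/water at 60 °C should take place at the C–I bonds ahead of the C–Br bonds. It should pass through methyl 1-(tert-butoxycarbonyl)-3-[1-(tert-butoxycarbonyl)-5-bromoindol-3-yl]-4-iodopyrrole-2-carboxylate F2 to methyl 1-(tert-butoxycarbonyl)-3,4-bis[1-(tert-butoxycarbonyl)-5-bromoindol-3-yl]pyrrole-2-carboxylate F3. Treatment of F3 with K2CO3 in MeOH/THF at 40 °C should remove all three Boc groups, and the fallback comes back to the route at 15.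

Step 3. C-acylation of the twice-iodinated, deactivated ring may be slow, and during a long reaction time acid-promoted iodine migration or loss and decomposition of the sensitive N–H pyrrole may take over.

The fallback sets out from 3, used crude, and replaces electrophilic acylation by directed metalation. Boc2O and DMAP in MeCN should give tert-butyl 3,4-diiodopyrrole-1-carboxylate F4. LiN(iPr)2 in THF at −78 °C should remove the C2 proton flanked by the carbamate and the C3 iodide, giving tert-butyl 3,4-diiodo-2-lithiopyrrole-1-carboxylate F5. The amide base does not undergo iodine–lithium exchange, and F5 is already the most stabilised lithio isomer, so no halogen migration is expected at this temperature. Quenching with methyl chloroformate at −78 °C should give 7 directly. The fallback comes back to the route at 7 and bypasses steps 3 to 5.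

Step 1. Under- and over-iodination, and migration of iodine from β to α positions under traces of acid, may give mixtures that are hard to separate.

The fallback sets out from 1 and introduces the halogens as bromine first. NBS (2.0 equiv) in THF at −78 °C should give 3,4-dibromo-1-(triisopropylsilyl)pyrrole F6 cleanly. Copper-catalysed aromatic halogen exchange would follow: CuI (10 mol %), NaI (4 equiv) and trans-N,N'-dimethylcyclohexane-1,2-diamine (20 mol %) in dioxane at 110 °C, driven by precipitation of NaBr. It should pass through 3-bromo-4-iodo-1-(triisopropylsilyl)pyrrole F7 and come back to the route at 2.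

**Further compounds**

F1 | step 9 | tert-butyl 5-bromo-3-(4,4,5,5-tetramethyl-1,3,2-dioxaborolan-2-yl)indole-1-carboxylate | CC(C)(C)OC(=O)n1cc(B2OC(C)(C)C(C)(C)O2)c2cc(Br)ccc21
F2 | step 9 | methyl 1-(tert-butoxycarbonyl)-3-[1-(tert-butoxycarbonyl)-5-bromoindol-3-yl]-4-iodopyrrole-2-carboxylate | COC(=O)c1c(-c2cn(C(=O)OC(C)(C)C)c3ccc(Br)cc23)c(I)cn1C(=O)OC(C)(C)C
F3 | step 9 | methyl 1-(tert-butoxycarbonyl)-3,4-bis[1-(tert-butoxycarbonyl)-5-bromoindol-3-yl]pyrrole-2-carboxylate | COC(=O)c1c(-c2cn(C(=O)OC(C)(C)C)c3ccc(Br)cc23)c(-c2cn(C(=O)OC(C)(C)C)c3ccc(Br)cc23)cn1C(=O)OC(C)(C)C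
F4 | step 3 | tert-butyl 3,4-diiodopyrrole-1-carboxylate | CC(C)(C)OC(=O)n1cc(I)c(I)c1
F5 | step 3 | tert-butyl 3,4-diiodo-2-lithiopyrrole-1-carboxylate | [Li]c1c(I)c(I)cn1C(=O)OC(C)(C)C
F6 | step 1 | 3,4-dibromo-1-(triisopropylsilyl)pyrrole | CC(C)[Si](C(C)C)(C(C)C)n1cc(Br)c(Br)c1
F7 | step 1 | 3-bromo-4-iodo-1-(triisopropylsilyl)pyrrole | CC(C)[Si](C(C)C)(C(C)C)n1cc(Br)c(I)c1
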